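**Retrosynthetic overview**

1. Feature: in the anisole ring (C4a, C5, C6, C7, C8, C8a) the methoxy group sits on C5, next to ring-fusion carbon C4a, and C6–C8 are CH. This is the pattern left when a 2-substituted furan (C8a, C8, C7, C6, O) and a terminal alkyne (C4a≡C5) isomerise on gold.
2. The last C–C bonds are therefore C4a–C8a and C5–C6. One step closes the carbocycle (C1–C4, C4a, C8a) and the benzene ring together and moves the furan oxygen to C5. After it come only O-methylation and one fluoride deprotection (C1 silyl ether, naphthol SEM ether), so the benzylic C1–OH never meets acid.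
3. The furan-yne is cut at C4–C2' (naphthyl): a stereoconvergent Ni-catalysed Negishi arylation of a racemic propargylic bromide with a 2-naphthyl(ethyl)zinc, made by SEM-directed ortho-lithiation and borylation of protected 8-methoxynaphthalen-1-ol.
4. The bromide comes from an aldehyde and a silylacetylide; the aldehyde comes from a 2-acylfuran whose Noyori transfer hydrogenation sets C1.
5. Ring order: furan and naphthalene are bought; the carbocycle and the anisole ring form together, last.

Key step: step 11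

Remark: skeleton atoms carry the tetralin numbering of the target (C1–C8a). At the arylated carbon the descriptor reads R in the silylalkyne and S in the terminal alkyne with no change in space, because C≡C–SiMe3 ranks above the naphthyl group and C≡CH below it.

**Route**

Step 1
Reactants: 1 N-methoxy-N-methylfuran-2-carboxamide; 2 but-3-en-1-ylmagnesium bromide
Product: 4 1-(furan-2-yl)pent-4-en-1-one, via magnesium hemiaminalate 3 (not isolated)
Conditions: THF, 0 °C to rt; then 1 M HCl, 0 °C
Reagents that add atoms: none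
Why: Weinreb ketone synthesis, in which the chelated tetrahedral adduct survives until work-up, so the Grignard reagent adds only once.

Step 2
Reactants: 4 1-(furan-2-yl)pent-4-en-1-one
Product: 5 (1S)-1-(furan-2-yl)pent-4-en-1-ol
Conditions: RuCl(p-cymene)[(S,S)-TsDPEN] (1 mol%), HCO2H/Et3N 5:2, rt
Reagents that add atoms: none
Why: Noyori asymmetric transfer hydrogenation, in which the 2-furyl group takes the aryl role, so the (S,S)-catalyst should give the (S)-carbinol (C1) as with aryl alkyl ketones and leave the terminal alkene alone.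

Step 3
Reactants: 5 (1S)-1-(furan-2-yl)pent-4-en-1-ol
Product: 6 tert-butyl{[(1S)-1-(furan-2-yl)pent-4-en-1-yl]oxy}dimethylsilane
Conditions: TBSCl, imidazole, DMF, rt
Reagents that add atoms: tert-butyldimethylsilyl chloride CC(C)(C)[Si](C)(C)Cl
Why: Standard imidazole-buffered silylation of a secondary alcohol, which keeps the acid-sensitive furfuryl carbinol away from acid and does not touch C1.

Step 4
Reactants: 6 tert-butyl{[(1S)-1-(furan-2-yl)pent-4-en-1-yl]oxy}dimethylsilane
Product: 8 (4S)-4-[(tert-butyldimethylsilyl)oxy]-4-(furan-2-yl)butanal, via pentane-1,2-diol 7 (not isolated)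
Conditions: OsO4 (2 mol%), NaIO4 (4 equiv), 2,6-lutidine, dioxane/H2O 3:1, rt
Reagents that add atoms: osmium tetroxide O=[Os](=O)(=O)=O (catalytic, reoxidised by sodium periodate [Na+].[O-][I](=O)(=O)=O)
Why: Lemieux–Johnson oxidative cleavage, in which the monosubstituted alkene should be dihydroxylated much faster than the aromatic furan and the lutidine buffer protects the silyl ether.

Step 5
Reactants: 8 (4S)-4-[(tert-butyldimethylsilyl)oxy]-4-(furan-2-yl)butanal; 9 ethynyltrimethylsilane
Product: 11 (3RS,6S)-6-[(tert-butyldimethylsilyl)oxy]-6-(furan-2-yl)-1-(trimethylsilyl)hex-1-yn-3-ol, via lithium silylacetylide 10 (not isolated)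
Conditions: n-BuLi, THF, −78 °C; then 8, −78 °C; aq. NH4Cl
Reagents that add atoms: none
Why: 1,2-Addition of a lithium acetylide to an aldehyde; the new carbinol is formed as both epimers on purpose, because this centre is erased and reset in step 9.

Step 6
Reactants: 11 (3RS,6S)-6-[(tert-butyldimethylsilyl)oxy]-6-(furan-2-yl)-1-(trimethylsilyl)hex-1-yn-3-ol
Product: 12 {[(1S,4RS)-4-bromo-1-(furan-2-yl)-6-(trimethylsilyl)hex-5-yn-1-yl]oxy}(tert-butyl)dimethylsilane
Conditions: CBr4, PPh3, CH2Cl2, 0 °C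
Reagents that add atoms: tetrabromomethane BrC(Br)(Br)Br
Why: Appel bromination under near-neutral conditions, in which the silyl group on the alkyne disfavours SN2' attack to a bromoallene and the furfuryl silyl ether sees no acid.

Step 7
Reactants: 13 8-methoxynaphthalen-1-ol
Product: 14 1-methoxy-8-{[2-(trimethylsilyl)ethoxy]methoxy}naphthalene
Conditions: NaH, DMF, 0 °C; then SEMCl, 0 °C to rt
Reagents that add atoms: 2-(trimethylsilyl)ethoxymethyl chloride C[Si](C)(C)CCOCCl
Why: Williamson-type O-alkylation of the naphthoxide, giving an acetal that directs the metalation of step 8 and is later cleaved by fluoride.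

Step 8
Reactants: 14 1-methoxy-8-{[2-(trimethylsilyl)ethoxy]methoxy}naphthalene
Product: 17 (8-methoxy-1-{[2-(trimethylsilyl)ethoxy]methoxy}naphthalen-2-yl)boronic acid, via 2-naphthyllithium 15 (not isolated), via lithium triisopropoxyborate 16 (not isolated)
Conditions: n-BuLi, TMEDA, THF, 0 °C; then B(OiPr)3, −78 °C to rt; aq. NH4Cl
Reagents that add atoms: triisopropyl borate CC(C)OB(OC(C)C)OC(C)C; water O
Why: Directed ortho-metalation, in which the acetal oxygens of the OSEM group guide lithiation to C2 (the only position ortho to it; the methoxy group is the weaker director), followed by borate trapping and hydrolysis.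

Step 9
Reactants: 12 {[(1S,4RS)-4-bromo-1-(furan-2-yl)-6-(trimethylsilyl)hex-5-yn-1-yl]oxy}(tert-butyl)dimethylsilane; 17 (8-methoxy-1-{[2-(trimethylsilyl)ethoxy]methoxy}naphthalen-2-yl)boronic acid
Product: 19 tert-butyl{[(1S,4R)-1-(furan-2-yl)-4-(8-methoxy-1-{[2-(trimethylsilyl)ethoxy]methoxy}naphthalen-2-yl)-6-(trimethylsilyl)hex-5-yn-1-yl]oxy}dimethylsilane, via naphthyl(ethyl)zinc 18 (not isolated)
Conditions: 17, Et2Zn (3 equiv), toluene, 60 °C, then evaporation; then 12, NiCl2·glyme (5 mol%), indanyl-pybox (6.5 mol%), DME, −20 °C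
Reagents that add atoms: none
Why: Stereoconvergent Ni/pybox-catalysed Negishi arylation of a racemic secondary propargylic bromide, in which both epimers give the same propargylic radical and the chiral aryl-nickel complex captures one face, so C4 is set by the catalyst (ligand antipode chosen for 4R after a pilot run with both antipodes) and the remote C1 centre has no say.

Step 10
Reactants: 19 tert-butyl{[(1S,4R)-1-(furan-2-yl)-4-(8-methoxy-1-{[2-(trimethylsilyl)ethoxy]methoxy}naphthalen-2-yl)-6-(trimethylsilyl)hex-5-yn-1-yl]oxy}dimethylsilane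
Product: 20 tert-butyl{[(1S,4S)-1-(furan-2-yl)-4-(8-methoxy-1-{[2-(trimethylsilyl)ethoxy]methoxy}naphthalen-2-yl)hex-5-yn-1-yl]oxy}dimethylsilane
Conditions: K2CO3 (cat.), MeOH, rt
Reagents that add atoms: none
Why: Methanolysis of the alkynyl C–Si bond by catalytic methoxide, which is too weak a base to remove the C4 proton and does not cleave the TBS ether or the SEM acetal.

Step 11
Reactants: 20 tert-butyl{[(1S,4S)-1-(furan-2-yl)-4-(8-methoxy-1-{[2-(trimethylsilyl)ethoxy]methoxy}naphthalen-2-yl)hex-5-yn-1-yl]oxy}dimethylsilane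
Product: 22 (5S,8R)-5-[(tert-butyldimethylsilyl)oxy]-8-(8-methoxy-1-{[2-(trimethylsilyl)ethoxy]methoxy}naphthalen-2-yl)-5,6,7,8-tetrahydronaphthalen-1-ol, via arene oxide 21 (not isolated)
Conditions: (JohnPhos)AuNTf2 (5 mol%), CH2Cl2, rt, argon
Reagents that add atoms: none
Why: Gold(I) activates the terminal alkyne and the furan attacks its internal carbon through the tether-bearing C2 in a 6-exo-dig closure, which forms C4a–C8a and the carbocycle and gives a cyclopropyl gold carbenoid. The carbenoid opens to a (Z)-dienone carbenoid, the former furan oxygen adds to the carbene carbon C5 to give an oxepine, and 6π-electrocyclisation to arene oxide 21 forms C5–C6 and the ring that becomes the arene; opening of the oxide with hydrogen shift gives the phenol. The closest known reaction type is the gold-catalysed furan-yne phenol synthesis, which gives isoindolines and indanes and, with four-atom O- and N-tethers, isochromans and tetrahydroisoquinolines that carry the hydroxyl next to the ring fusion on the alkyne side; the all-carbon four-atom tether is the same reaction on a new molecule. No stereocentre is formed: C1 and C4 sit on the tether and take no part in any bond change, so the (1S,4S) alkyne should give the trans (1S,4R) tetralin. The step needs exo attack, the furan (not the naphthalene or the acetal oxygen) as nucleophile, and oxygen on C5, not on C6. These are secured by the terminal alkyne, by the higher nucleophilicity of the furan, and by opening of the oxide at C6–O, which puts charge on C4a and C8 and away from the siloxy-bearing C1; the neutral phosphine-gold(I) triflimide is too weak a Lewis acid to ionise the furfuryl silyl ether.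

Step 12
Reactants: 22 (5S,8R)-5-[(tert-butyldimethylsilyl)oxy]-8-(8-methoxy-1-{[2-(trimethylsilyl)ethoxy]methoxy}naphthalen-2-yl)-5,6,7,8-tetrahydronaphthalen-1-ol
Product: 23 tert-butyl{[(1S,4R)-5-methoxy-4-(8-methoxy-1-{[2-(trimethylsilyl)ethoxy]methoxy}naphthalen-2-yl)-1,2,3,4-tetrahydronaphthalen-1-yl]oxy}dimethylsilane
Conditions: MeI, K2CO3, DMF, rt
Reagents that add atoms: iodomethane CI
Why: Williamson O-methylation of the only free hydroxyl, the C5 phenol, under conditions that leave the silyl ether and the SEM acetal intact.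

Step 13
Reactants: 23 tert-butyl{[(1S,4R)-5-methoxy-4-(8-methoxy-1-{[2-(trimethylsilyl)ethoxy]methoxy}naphthalen-2-yl)-1,2,3,4-tetrahydronaphthalen-1-yl]oxy}dimethylsilane
Product: 24 (1S,4R)-4-(1-hydroxy-8-methoxynaphthalen-2-yl)-5-methoxy-1,2,3,4-tetrahydronaphthalen-1-ol
Conditions: TBAF (6 equiv), ethylenediamine, DMF, 60 °C; aq. NH4Cl
Reagents that add atoms: none
Why: Fluoride-induced desilylation cleaves the TBS ether and attacks the SiMe3 group of the SEM acetal, which fragments to ethene, formaldehyde (trapped by the diamine) and the naphthoxide; without acid the benzylic C1–OH cannot ionise and both stereocentres stay as set.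

**Compound list**

1 | N-methoxy-N-methylfuran-2-carboxamide | CON(C)C(=O)c1ccco1 | starting material
2 | but-3-en-1-ylmagnesium bromide | C=CCC[Mg]Br | starting material
3 | bromomagnesium 1-(furan-2-yl)-1-[methoxy(methyl)amino]pent-4-en-1-olate | C=CCCC(O[Mg]Br)(N(C)OC)c1ccco1 | intermediate
4 | 1-(furan-2-yl)pent-4-en-1-one | C=CCCC(=O)c1ccco1 | intermediate
5 | (1S)-1-(furan-2-yl)pent-4-en-1-ol | C=CCC[C@H](O)c1ccco1 | intermediate
6 | tert-butyl{[(1S)-1-(furan-2-yl)pent-4-en-1-yl]oxy}dimethylsilane | C=CCC[C@H](O[Si](C)(C)C(C)(C)C)c1ccco1 | intermediate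
7 | (5S)-5-[(tert-butyldimethylsilyl)oxy]-5-(furan-2-yl)pentane-1,2-diol | OCC(O)CC[C@H](O[Si](C)(C)C(C)(C)C)c1ccco1 | intermediate
8 | (4S)-4-[(tert-butyldimethylsilyl)oxy]-4-(furan-2-yl)butanal | O=CCC[C@H](O[Si](C)(C)C(C)(C)C)c1ccco1 | intermediate
9 | ethynyltrimethylsilane | C#C[Si](C)(C)C | starting material
10 | lithium (trimethylsilyl)acetylide | [Li]C#C[Si](C)(C)C | intermediate
11 | (3RS,6S)-6-[(tert-butyldimethylsilyl)oxy]-6-(furan-2-yl)-1-(trimethylsilyl)hex-1-yn-3-ol | C[Si](C)(C)C#CC(O)CC[C@H](O[Si](C)(C)C(C)(C)C)c1ccco1 | intermediate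
12 | {[(1S,4RS)-4-bromo-1-(furan-2-yl)-6-(trimethylsilyl)hex-5-yn-1-yl]oxy}(tert-butyl)dimethylsilane | C[Si](C)(C)C#CC(Br)CC[C@H](O[Si](C)(C)C(C)(C)C)c1ccco1 | intermediate
13 | 8-methoxynaphthalen-1-ol | COc1cccc2cccc(O)c12 | starting material
14 | 1-methoxy-8-{[2-(trimethylsilyl)ethoxy]methoxy}naphthalene | COc1cccc2cccc(OCOCC[Si](C)(C)C)c12 | intermediate
15 | (8-methoxy-1-{[2-(trimethylsilyl)ethoxy]methoxy}naphthalen-2-yl)lithium | COc1cccc2ccc([Li])c(OCOCC[Si](C)(C)C)c12 | intermediate
16 | lithium triisopropoxy(8-methoxy-1-{[2-(trimethylsilyl)ethoxy]methoxy}naphthalen-2-yl)borate | [Li+].COc1cccc2ccc([B-](OC(C)C)(OC(C)C)OC(C)C)c(OCOCC[Si](C)(C)C)c12 | intermediate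
17 | (8-methoxy-1-{[2-(trimethylsilyl)ethoxy]methoxy}naphthalen-2-yl)boronic acid | COc1cccc2ccc(B(O)O)c(OCOCC[Si](C)(C)C)c12 | intermediate
18 | ethyl(8-methoxy-1-{[2-(trimethylsilyl)ethoxy]methoxy}naphthalen-2-yl)zinc | CC[Zn]c1ccc2cccc(OC)c2c1OCOCC[Si](C)(C)C | intermediate
19 | tert-butyl{[(1S,4R)-1-(furan-2-yl)-4-(8-methoxy-1-{[2-(trimethylsilyl)ethoxy]methoxy}naphthalen-2-yl)-6-(trimethylsilyl)hex-5-yn-1-yl]oxy}dimethylsilane | C[Si](C)(C)C#C[C@@H](c1ccc2cccc(OC)c2c1OCOCC[Si](C)(C)C)CC[C@H](O[Si](C)(C)C(C)(C)C)c1ccco1 | intermediate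
20 | tert-butyl{[(1S,4S)-1-(furan-2-yl)-4-(8-methoxy-1-{[2-(trimethylsilyl)ethoxy]methoxy}naphthalen-2-yl)hex-5-yn-1-yl]oxy}dimethylsilane | C#C[C@@H](c1ccc2cccc(OC)c2c1OCOCC[Si](C)(C)C)CC[C@H](O[Si](C)(C)C(C)(C)C)c1ccco1 | intermediate
21 | C5–C6 arene oxide of 22 (target numbering; epoxide carbons unassigned) | C1=CC2=C(C3OC13)[C@@H](c1ccc3cccc(OC)c3c1OCOCC[Si](C)(C)C)CC[C@@H]2O[Si](C)(C)C(C)(C)C | intermediate
22 | (5S,8R)-5-[(tert-butyldimethylsilyl)oxy]-8-(8-methoxy-1-{[2-(trimethylsilyl)ethoxy]methoxy}naphthalen-2-yl)-5,6,7,8-tetrahydronaphthalen-1-ol | Oc1cccc2c1[C@@H](c1ccc3cccc(OC)c3c1OCOCC[Si](C)(C)C)CC[C@@H]2O[Si](C)(C)C(C)(C)C | intermediate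
23 | tert-butyl{[(1S,4R)-5-methoxy-4-(8-methoxy-1-{[2-(trimethylsilyl)ethoxy]methoxy}naphthalen-2-yl)-1,2,3,4-tetrahydronaphthalen-1-yl]oxy}dimethylsilane | COc1cccc2c1[C@@H](c1ccc3cccc(OC)c3c1OCOCC[Si](C)(C)C)CC[C@@H]2O[Si](C)(C)C(C)(C)C | intermediate
24 | (1S,4R)-4-(1-hydroxy-8-methoxynaphthalen-2-yl)-5-methoxy-1,2,3,4-tetrahydronaphthalen-1-ol | COc1cccc2c1[C@@H](c1ccc3cccc(OC)c3c1O)CC[C@@H]2O | target

**Count**

Total steps: 13. Longest linear sequence: 11 steps (steps 1–6 and 9–13, from amide 1); the naphthalene branch (steps 7 and 8) joins at step 9.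

**Steps most likely to fail**

1. Step 11. The 6-exo attack over a flexible all-carbon tether may be slower than side paths at the gold-activated alkyne (hydration, attack by the neighbouring acetal oxygen, oligomerisation), and the arene oxide may open partly toward the C6 phenol. The fallback sets out from boronic acid 17 and returns at target 24; it takes the carbocycle and the anisole ring ready-made and sets C4 on the ring. Purchased 5-methoxy-3,4-dihydronaphthalen-1(2H)-one F1 is reduced with the catalyst of step 2 to (1S)-5-methoxy-1,2,3,4-tetrahydronaphthalen-1-ol F2. Acetylation (Ac2O, pyridine) gives (1S)-5-methoxy-1,2,3,4-tetrahydronaphthalen-1-yl acetate F3, whose C1–H is deactivated, so chromium(VI) oxidation (CrO3, aqueous AcOH) should attack the remaining benzylic CH2 and give (1S)-5-methoxy-4-oxo-1,2,3,4-tetrahydronaphthalen-1-yl acetate F4. Enol triflation (LiHMDS, PhNTf2, THF, −78 °C) gives (1S)-5-methoxy-4-[(trifluoromethanesulfonyl)oxy]-1,2-dihydronaphthalen-1-yl acetate F5. Suzuki–Miyaura coupling with 17 (Pd(dppf)Cl2, K3PO4, THF/H2O, 40 °C) gives (1S)-5-methoxy-4-(8-methoxy-1-{[2-(trimethylsilyl)ethoxy]methoxy}naphthalen-2-yl)-1,2-dihydronaphthalen-1-yl acetate F6, and K2CO3/MeOH frees the homoallylic alcohol (1S)-5-methoxy-4-(8-methoxy-1-{[2-(trimethylsilyl)ethoxy]methoxy}naphthalen-2-yl)-1,2-dihydronaphthalen-1-ol F7. Hydroxyl-directed hydrogenation with Crabtree's catalyst (H2, CH2Cl2) should deliver hydrogen to C4 from the face of the C1 hydroxyl, which places the naphthyl group trans and gives (1S,4R)-5-methoxy-4-(8-methoxy-1-{[2-(trimethylsilyl)ethoxy]methoxy}naphthalen-2-yl)-1,2,3,4-tetrahydronaphthalen-1-ol F8. The fluoride conditions of step 13 then remove the SEM group and give 24.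

2. Step 9. Transmetalation of the ortho-substituted naphthylzinc may be slow and the facial discrimination of the propargylic radical poor, so conversion or the ratio at C4 may be low. The fallback sets out from bromide 12 and boronic acid 17 and returns at phenol 22; it gives up catalyst control at C4 and separates on the ring. The coupling is run with zinc reagent 18 and an achiral nickel–terpyridine catalyst (NiCl2·glyme, terpyridine, DME, rt) to give tert-butyl{[(1S,4RS)-1-(furan-2-yl)-4-(8-methoxy-1-{[2-(trimethylsilyl)ethoxy]methoxy}naphthalen-2-yl)-6-(trimethylsilyl)hex-5-yn-1-yl]oxy}dimethylsilane F9. Desilylation as in step 10 gives the epimeric alkynes tert-butyl{[(1S,4RS)-1-(furan-2-yl)-4-(8-methoxy-1-{[2-(trimethylsilyl)ethoxy]methoxy}naphthalen-2-yl)hex-5-yn-1-yl]oxy}dimethylsilane F10, and the conditions of step 11 give the cis/trans pair (5S,8RS)-5-[(tert-butyldimethylsilyl)oxy]-8-(8-methoxy-1-{[2-(trimethylsilyl)ethoxy]methoxy}naphthalen-2-yl)-5,6,7,8-tetrahydronaphthalen-1-ol F11. On the rigid tetralin the two 1,4-diastereomers should separate on silica; the trans isomer is 22.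

3. Step 4. Osmium tetroxide and periodate may oxidise the electron-rich furan in competition with the alkene. The fallback sets out from amide 1 and returns at aldehyde 8; it carries the aldehyde as an acetal, so no oxidant meets the furan. Purchased [2-(1,3-dioxolan-2-yl)ethyl]magnesium bromide F12 adds to 1 as in step 1 to give 3-(1,3-dioxolan-2-yl)-1-(furan-2-yl)propan-1-one F13. Transfer hydrogenation as in step 2 gives (1S)-3-(1,3-dioxolan-2-yl)-1-(furan-2-yl)propan-1-ol F14, and silylation as in step 3 gives tert-butyl{[(1S)-3-(1,3-dioxolan-2-yl)-1-(furan-2-yl)propoxy]}dimethylsilane F15. Acetal hydrolysis (PPTS, acetone/H2O, 50 °C) releases 8.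

**Further compounds**

F1 | step 11 | 5-methoxy-3,4-dihydronaphthalen-1(2H)-one | COc1cccc2c1CCCC2=O
F2 | step 11 | (1S)-5-methoxy-1,2,3,4-tetrahydronaphthalen-1-ol | COc1cccc2c1CCC[C@@H]2O
F3 | step 11 | (1S)-5-methoxy-1,2,3,4-tetrahydronaphthalen-1-yl acetate | COc1cccc2c1CCC[C@@H]2OC(C)=O
F4 | step 11 | (1S)-5-methoxy-4-oxo-1,2,3,4-tetrahydronaphthalen-1-yl acetate | COc1cccc2c1C(=O)CC[C@@H]2OC(C)=O
F5 | step 11 | (1S)-5-methoxy-4-[(trifluoromethanesulfonyl)oxy]-1,2-dihydronaphthalen-1-yl acetate | COc1cccc2c1C(OS(=O)(=O)C(F)(F)F)=CC[C@@H]2OC(C)=O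
F6 | step 11 | (1S)-5-methoxy-4-(8-methoxy-1-{[2-(trimethylsilyl)ethoxy]methoxy}naphthalen-2-yl)-1,2-dihydronaphthalen-1-yl acetate | COc1cccc2c1C(c1ccc3cccc(OC)c3c1OCOCC[Si](C)(C)C)=CC[C@@H]2OC(C)=O
F7 | step 11 | (1S)-5-methoxy-4-(8-methoxy-1-{[2-(trimethylsilyl)ethoxy]methoxy}naphthalen-2-yl)-1,2-dihydronaphthalen-1-ol | COc1cccc2c1C(c1ccc3cccc(OC)c3c1OCOCC[Si](C)(C)C)=CC[C@@H]2O
F8 | step 11 | (1S,4R)-5-methoxy-4-(8-methoxy-1-{[2-(trimethylsilyl)ethoxy]methoxy}naphthalen-2-yl)-1,2,3,4-tetrahydronaphthalen-1-ol | COc1cccc2c1[C@@H](c1ccc3cccc(OC)c3c1OCOCC[Si](C)(C)C)CC[C@@H]2O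
F9 | step 9 | tert-butyl{[(1S,4RS)-1-(furan-2-yl)-4-(8-methoxy-1-{[2-(trimethylsilyl)ethoxy]methoxy}naphthalen-2-yl)-6-(trimethylsilyl)hex-5-yn-1-yl]oxy}dimethylsilane | C[Si](C)(C)C#CC(c1ccc2cccc(OC)c2c1OCOCC[Si](C)(C)C)CC[C@H](O[Si](C)(C)C(C)(C)C)c1ccco1
F10 | step 9 | tert-butyl{[(1S,4RS)-1-(furan-2-yl)-4-(8-methoxy-1-{[2-(trimethylsilyl)ethoxy]methoxy}naphthalen-2-yl)hex-5-yn-1-yl]oxy}dimethylsilane | C#CC(c1ccc2cccc(OC)c2c1OCOCC[Si](C)(C)C)CC[C@H](O[Si](C)(C)C(C)(C)C)c1ccco1
F11 | step 9 | (5S,8RS)-5-[(tert-butyldimethylsilyl)oxy]-8-(8-methoxy-1-{[2-(trimethylsilyl)ethoxy]methoxy}naphthalen-2-yl)-5,6,7,8-tetrahydronaphthalen-1-ol | Oc1cccc2c1C(c1ccc3cccc(OC)c3c1OCOCC[Si](C)(C)C)CC[C@@H]2O[Si](C)(C)C(C)(C)C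
F12 | step 4 | [2-(1,3-dioxolan-2-yl)ethyl]magnesium bromide | Br[Mg]CCC1OCCO1
F13 | step 4 | 3-(1,3-dioxolan-2-yl)-1-(furan-2-yl)propan-1-one | O=C(CCC1OCCO1)c1ccco1
F14 | step 4 | (1S)-3-(1,3-dioxolan-2-yl)-1-(furan-2-yl)propan-1-ol | C1(CC[C@H](O)c2ccco2)OCCO1
F15 | step 4 | tert-butyl{[(1S)-3-(1,3-dioxolan-2-yl)-1-(furan-2-yl)propoxy]}dimethylsilane | C1(CC[C@H](O[Si](C)(C)C(C)(C)C)c2ccco2)OCCO1
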